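common to all: gas 36 mM (held)

| charge | solid substrate | remark | time |
|---|---|---|---|
| delta | 0.81 M | the very flask that is asked about, followed so far |  |
| zeta | 0.54 M | run made earlier |  |
| flask | 0.81 M |  | 20 h |

| run | time / h | target / % |
|---|---|---|
| delta | 0.333 | 1 |
| delta | 0.667 | 1 |
| delta | 1.50 | 3 |
| delta | 4.00 | 18 |
| zeta | 1.00 | 5 |
| zeta | 2.50 | 15 |
| zeta | 6.00 | 46 |
| zeta | 15.0 | 87 |

(each reading ± 1.5 percentage points)

- as a solid, counted per litre of solution: solid substrate
- at the start none of the gas is in solution
- at the start none of the solid substrate is in solution

- autumn: doubling the solubility of the solid substrate, all else as stated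
- noon: doubling the transfer coefficient of the gas, all else as stated
- summer: doubling the saturation concentration of gas, all else as stated
- dusk: doubling the dissolution coefficient of the solid substrate, all else as stated

- the target standing at 20 h, as a percentage of the solid substrate charged
- the change that raises the amount of target at 20 h, in percent of the solid substrate charged most ("none" if none brings more than 2 percentage points) (autumn / noon / summer / dusk / none)
- amount of target at 20 h, in percent of the solid substrate charged, after autumn

- No rate constant is given for these flasks, but one time can be read from the runs: the clearing time, the hours a flask's whole charge would take at the steady pace of its straight stretch (its zero-order stretch).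
- In the zeta run, the readings at 2.50 h and 6.00 h give 11.3 h. In the delta run, the readings at 1.50 h and 4.00 h give 16.7 h.
- Scaling the zeta time up to the delta charge gives 16.9 h, close to the delta value, so the clearing time grows with the charge.
- A first estimate for the delta flask, 20 h divided by 16.9 h, gives 118%, which is impossible. The pace must also fall late, because the zeta run gained 41 percentage points from 6.00 h to 15.0 h, while steady pace gives 79.6%.
- A better estimate treats the two flasks as one curve shifted in time, which cancels the slow first hour. The delta flask at 20 h stands 3.06 h past its clearing time, which matches the zeta run at 14.4 h.
- The 13.0% of the zeta charge not standing as target at 15.0 h is 8.67% of the delta charge.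
- But that reading lies later than the matching time. At steady pace, the gap adds up to 3.81%, so my estimate for target is 87.5% to 91.3%.
- The forecast gives 90%, names summer as best, and puts autumn at 94%, holding that “Doubling the gas saturation doubles the rate whether or not transfer limits”.
- The flask gives 88.5%, summer adds 3.1 points, and autumn gives 89.8%.

    target ⇌ isomer of the product (K = 0.210, k = 0.00833 /h)
    gas ⇌ reagent, rate k2*(csat - [reagent]) (kL = 151 /h)
    dissolved substrate + reagent → target (k = 5.99 /M/h)
    solid substrate ⇌ dissolved substrate, rate k4*(cs4 - [dissolved substrate]) while solid is left; crystals form when [dissolved substrate] > cs4 (solubility = 0.430 M, k = 0.374 /h)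

- At 20.0 h, this flask also holds 6.76% isomer of the product and 4.77% dissolved substrate. The clearing time, put to use on this flask at 10.0 h, gives 59.2%, and target stands at 58.0%. For the neighbour flask with 2.0 M of solid substrate, the clearing time is 41.8 h, longer than 20 h. Steady pace there gives 47.8%, and that neighbour flask holds 50.3% target.

The runs were computed for an exercise; scatter was added.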